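With the core numbered C1–C9 (C9 the bridging ketone, C8 the gem-dimethyl carbon, C7 the prenylated methine; ring A = C1–C5/C9, ring B = C5–C9/C1), both rings are opened at C1–C9 and C7–C8, which leaves an acyclic, enantiopure polyketide-type keto ester. The key step exploits C1 as the α-carbon shared by the C2 and C9 carbonyls of ring A, and the adjacent quaternary C8. In one flask a polyanion Dieckmann closure makes C1–C9, then iron-hydride hydrogen-atom transfer to an isopropenyl group on C1 gives the tertiary C8 radical, which adds 6-exo to a tethered enoate to make C7–C8. The auxiliary-set C5 centre relays to C1 and C7.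

Key step: step 11

Assumption: the sense of induction in step 3 is matched to the required (R)-centre by the choice of valine ester enantiomer (and of coordinating additive), and polyketone intermediates are drawn as single tautomers.

Remarks on names: core locants C1–C9 in descriptive names follow the target. "Bridged aroyl" stands for [2,2,4,4-tetraisopropylbenzo[f][1,3,5,2,4]trioxadisilepin-7-yl]carbonyl, that is, 3,4-dihydroxybenzoyl with both oxygens joined through one Si(i-Pr)2–O–Si(i-Pr)2 unit.

Step 1
Reactants: 1 methyl acetoacetate; 2 geranyl bromide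
Product: 3 methyl (4E)-2-acetyl-5,9-dimethyldeca-4,8-dienoate (racemic)
Conditions: K2CO3, acetone, 56 °C
Reagents that add atoms: none
Why: SN2 C-alkylation of the acetoacetate enolate by the primary allylic bromide (acetoacetic ester alkylation) should leave the E alkene untouched; the new centre is racemic and is replaced in step 3.

Step 2
Reactants: 3 methyl (4E)-2-acetyl-5,9-dimethyldeca-4,8-dienoate; 4 D- or L-valine tert-butyl ester (the enantiomer that gives the (2R) product 8 in step 3)
Product: 5 methyl (2Z,4E)-2-{1-[(1-tert-butoxy-3-methyl-1-oxobutan-2-yl)amino]ethylidene}-5,9-dimethyldeca-4,8-dienoate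
Conditions: AcOH (cat.), 4 Å molecular sieves, benzene, reflux
Reagents that add atoms: none
Why: Condensation of the β-keto ester with the primary amine (enamine formation) should give the hydrogen-bonded (Z)-enamino ester that carries the chiral auxiliary, the weak acid leaving the tert-butyl ester intact.

Step 3
Reactants: 5 the (Z)-enamino ester; 6 allyl bromide
Product: 8 methyl (2R,4E)-2-acetyl-5,9-dimethyl-2-(prop-2-en-1-yl)deca-4,8-dienoate, via alkylated imine 7 (not isolated)
Conditions: LiN(i-Pr)2, toluene–THF, −78 °C; 6; then aq. AcOH/NaOAc, rt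
Reagents that add atoms: water, O
Why: In the chelated lithio-enamine the auxiliary's isopropyl and tert-butyl ester groups shield one face, so allylation should set the C5 quaternary centre (auxiliary-controlled asymmetric alkylation of an α-substituted β-keto ester), and mild hydrolysis releases the ketone and the auxiliary.

Step 4
Reactants: 9 3-methylbut-2-enoic acid; 2 geranyl bromide
Product: 10 (4E)-5,9-dimethyl-2-(prop-1-en-2-yl)deca-4,8-dienoic acid (racemic)
Conditions: LiN(i-Pr)2 (2.2 equiv), THF, −78 to 0 °C; 2; then 1 M HCl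
Reagents that add atoms: none
Why: The dienolate dianion should be alkylated at the α-carbon (deconjugative α-alkylation), placing the geranyl and isopropenyl groups on the future C1; this centre is racemic and is erased in step 11.

Step 5
Reactants: 10 (4E)-5,9-dimethyl-2-(prop-1-en-2-yl)deca-4,8-dienoic acid; 8 methyl (2R,4E)-2-acetyl-5,9-dimethyl-2-(prop-2-en-1-yl)deca-4,8-dienoate
Product: 12 methyl (2R,4E)-2-[(6E)-7,11-dimethyl-3-oxo-4-(prop-1-en-2-yl)dodeca-6,10-dienoyl]-5,9-dimethyl-2-(prop-2-en-1-yl)deca-4,8-dienoate (both epimers at the isopropenyl-bearing carbon), via acid chloride 11 (not isolated)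
Conditions: 10, 1-chloro-N,N,2-trimethylprop-1-en-1-amine, CH2Cl2, 0 °C; then 8, MgBr2·OEt2, i-Pr2NEt, CH2Cl2, rt
Reagents that add atoms: none
Why: Neutral acid chloride formation followed by magnesium-mediated soft enolisation of the only enolisable position of 8 (the acetyl CH3) should give C-acylation to the 1,3-diketone (crossed Claisen-type acylation) without touching C5.

Step 6
Reactants: 13 3,4-dihydroxybenzaldehyde; 14 1,3-dichloro-1,1,3,3-tetraisopropyldisiloxane
Product: 15 2,2,4,4-tetraisopropylbenzo[f][1,3,5,2,4]trioxadisilepine-7-carbaldehyde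
Conditions: imidazole, DMF, 0 °C to rt
Reagents that add atoms: none
Why: One molecule of the bifunctional dichlorodisiloxane should silylate one phenol and then close the unstrained seven-membered ring on the ortho phenol (cyclic silyl ether formation), so a single reagent masks the whole catechol while the aldehyde is inert.

Step 7
Reactants: 15 the bridged aldehyde
Product: 16 2,2,4,4-tetraisopropylbenzo[f][1,3,5,2,4]trioxadisilepine-7-carboxylic acid
Conditions: NaClO2, NaH2PO4, 2-methylbut-2-ene, t-BuOH/H2O, rt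
Reagents that add atoms: sodium chlorite, [Na+].[O-]Cl=O
Why: Chlorite at about pH 4 should oxidise the aldehyde to the acid (Pinnick oxidation) while the alkene scavenger removes hypochlorous acid, conditions that hindered aryl silyl ethers and the arene tolerate.

Step 8
Reactants: 16 the bridged acid
Product: 17 2,2,4,4-tetraisopropylbenzo[f][1,3,5,2,4]trioxadisilepine-7-carbonyl chloride
Conditions: 1-chloro-N,N,2-trimethylprop-1-en-1-amine, CH2Cl2, 0 °C to rt
Reagents that add atoms: 1-chloro-N,N,2-trimethylprop-1-en-1-amine, CC(C)=C(Cl)N(C)C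
Why: The α-chloroenamine should convert the acid into the acid chloride under neutral conditions (acid chloride formation without release of HCl), so the Si–O bonds are not exposed to acid.

Step 9
Reactants: 12 the 1,3-diketone; 17 the bridged aroyl chloride
Product: 18 methyl (2R,4E)-2-[(6E)-2-(bridged aroyl)-7,11-dimethyl-3-oxo-4-(prop-1-en-2-yl)dodeca-6,10-dienoyl]-5,9-dimethyl-2-(prop-2-en-1-yl)deca-4,8-dienoate
Conditions: MgCl2, pyridine, CH2Cl2, 0 °C to rt
Reagents that add atoms: none
Why: The magnesium chelate of the 1,3-diketone should be acylated at the central carbon C3 (magnesium-enolate C-acylation), which installs the aroyl group and blocks C3 as a nucleophile in later steps.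

Step 10
Reactants: 18 the allyl triketone; 19 methyl acrylate
Product: 20 methyl (2R,4E)-2-[(6E)-2-(bridged aroyl)-7,11-dimethyl-3-oxo-4-(prop-1-en-2-yl)dodeca-6,10-dienoyl]-2-[(2E)-4-methoxy-4-oxobut-2-en-1-yl]-5,9-dimethyldeca-4,8-dienoate
Conditions: second-generation Hoveyda–Grubbs catalyst (5 mol%), CH2Cl2, 40 °C
Reagents that add atoms: none
Why: Olefin cross-metathesis should engage only the terminal allyl group (the trisubstituted and 1,1-disubstituted alkenes are much slower) and give the E enoate that serves as radical acceptor.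

Step 11
Reactants: 20 the enoate triketone
Product: 22 methyl 2-[(1S,5S,7S)-3-(bridged aroyl)-1,5-bis[(2E)-3,7-dimethylocta-2,6-dien-1-yl]-4-hydroxy-8,8-dimethyl-2,9-dioxobicyclo[3.3.1]non-3-en-7-yl]acetate, via monocyclic trione 21 (not isolated)
Conditions: lithium 2,2,6,6-tetramethylpiperidide (2.3 equiv), THF, −78 to −20 °C; AcOH; then Fe(acac)3 (30 mol%), PhSiH3, EtOH/(CH2OH)2, 60 °C (one flask)
Reagents that add atoms: none
Why: The hindered amide base should convert 20 into its dianion (triketonate plus the C1 enolate, which is extended through the isopropenyl group), whose C1 carbon attacks the C9 ester in a Dieckmann closure driven by the stabilised product anion; after neutralisation, iron-hydride hydrogen-atom transfer to the isopropenyl group gives the tertiary C8 radical, which adds to the enoate β-carbon C7, and the α-ester radical is reduced and protonated. The closest known reactions are the terminal acylation of β-polyketone polyanions and the iron-catalysed reductive coupling of unactivated olefins with acrylates (Giese type). Ring A closes 6-exo-trig at the ester carbonyl and ring B 6-exo-trig at C7 through a chair in which C8 and C6 are both axial on ring A. C1 is not controlled in the Dieckmann stage, but only the epimer with the isopropenyl group cis to the butenoate arm can reach C7, so the bicycle forms with C1 tied to the preset C5 while the other epimer stays monocyclic; C7 is set by the chair-like transition state, which places the ester-bearing terminus exo (equatorial), away from ring A. The step needs hydrogen-atom transfer at the isopropenyl group and not at the four trisubstituted alkenes, and attack at C7 and not at the enoate α-carbon: the first rests on the higher reactivity of 1,1-disubstituted olefins, the second on the polarity match of the nucleophilic tertiary radical with the β-carbon, while the C3 aroyl group prevents enolate Michael addition to the enoate.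

Step 12
Reactants: 22 the bicyclic methyl ester
Product: 23 2-[(1S,5S,7S)-3-(bridged aroyl)-1,5-bis[(2E)-3,7-dimethylocta-2,6-dien-1-yl]-4-hydroxy-8,8-dimethyl-2,9-dioxobicyclo[3.3.1]non-3-en-7-yl]acetaldehyde
Conditions: i-Bu2AlH (3 equiv), CH2Cl2, −78 °C; aq. potassium sodium tartrate
Reagents that add atoms: none
Why: At −78 °C the unhindered methyl ester should stop at the tetrahedral aluminate and give the aldehyde on work-up (partial ester reduction), the enolised triketone being masked as its aluminium enolate and the C9 ketone shielded by two quaternary carbons.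

Step 13
Reactants: 23 the bicyclic aldehyde; 24 isopropyltriphenylphosphonium iodide
Product: 25 (1S,5S,7R)-3-(bridged aroyl)-1,5-bis[(2E)-3,7-dimethylocta-2,6-dien-1-yl]-4-hydroxy-8,8-dimethyl-7-(3-methylbut-2-en-1-yl)bicyclo[3.3.1]non-3-ene-2,9-dione
Conditions: 24, KN(SiMe3)2 (excess), THF, 0 °C; then 23, −78 °C to rt
Reagents that add atoms: none
Why: The non-stabilised ylide should olefinate the aldehyde selectively over the hindered and enolised ketones (Wittig reaction), giving the prenyl group, which has no E/Z issue.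

Step 14
Reactants: 25 the disiloxane-bridged bicycle
Product: 26 (1S,5S,7R)-3-(3,4-dihydroxybenzoyl)-1,5-bis[(2E)-3,7-dimethylocta-2,6-dien-1-yl]-4-hydroxy-8,8-dimethyl-7-(3-methylbut-2-en-1-yl)bicyclo[3.3.1]non-3-ene-2,9-dione
Conditions: Bu4NF, AcOH, THF, 0 °C
Reagents that add atoms: none
Why: Buffered fluoride should cleave both aryl Si–O bonds of the disiloxane bridge (desilylation) without affecting the acid-sensitive polyprenyl alkenes or the enolised triketone.

Compound list
1 | methyl acetoacetate | CC(=O)CC(=O)OC | starting material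
2 | geranyl bromide, (2E)-1-bromo-3,7-dimethylocta-2,6-diene | CC(C)=CCC/C(C)=C/CBr | starting material
3 | methyl (4E)-2-acetyl-5,9-dimethyldeca-4,8-dienoate (racemic) | CC(C)=CCC/C(C)=C/CC(C(C)=O)C(=O)OC | intermediate
4 | D- or L-valine tert-butyl ester (a single enantiomer; the structures of 4, 5 and 7 do not show its hand) | CC(C)C(N)C(=O)OC(C)(C)C | starting material
5 | methyl (2Z,4E)-2-{1-[(1-tert-butoxy-3-methyl-1-oxobutan-2-yl)amino]ethylidene}-5,9-dimethyldeca-4,8-dienoate | COC(=O)/C(C/C=C(\C)CCC=C(C)C)=C(/C)NC(C(C)C)C(=O)OC(C)(C)C | intermediate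
6 | allyl bromide | C=CCBr | starting material
7 | alkylated imine: N-(1-tert-butoxy-3-methyl-1-oxobutan-2-yl) imine of 8 at the acetyl carbonyl, (2R) at the quaternary carbon | CC(C)=CCC/C(C)=C/C[C@](C(C)=NC(C(C)C)C(=O)OC(C)(C)C)(C(=O)OC)CC=C | intermediate
8 | methyl (2R,4E)-2-acetyl-5,9-dimethyl-2-(prop-2-en-1-yl)deca-4,8-dienoate | CC(C)=CCC/C(C)=C/C[C@](C(C)=O)(C(=O)OC)CC=C | intermediate
9 | 3-methylbut-2-enoic acid | CC(C)=CC(=O)O | starting material
10 | (4E)-5,9-dimethyl-2-(prop-1-en-2-yl)deca-4,8-dienoic acid (racemic) | CC(=C)C(C/C=C(\C)CCC=C(C)C)C(=O)O | intermediate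
11 | (4E)-5,9-dimethyl-2-(prop-1-en-2-yl)deca-4,8-dienoyl chloride | CC(=C)C(C/C=C(\C)CCC=C(C)C)C(Cl)=O | intermediate
12 | methyl (2R,4E)-2-[(6E)-7,11-dimethyl-3-oxo-4-(prop-1-en-2-yl)dodeca-6,10-dienoyl]-5,9-dimethyl-2-(prop-2-en-1-yl)deca-4,8-dienoate (both epimers at the isopropenyl-bearing carbon) | CC(C)=CCC/C(C)=C/C[C@](C(=O)CC(=O)C(C/C=C(\C)CCC=C(C)C)C(C)=C)(C(=O)OC)CC=C | intermediate
13 | 3,4-dihydroxybenzaldehyde | O=Cc1ccc(O)c(O)c1 | starting material
14 | 1,3-dichloro-1,1,3,3-tetraisopropyldisiloxane | CC(C)[Si](Cl)(C(C)C)O[Si](Cl)(C(C)C)C(C)C | starting material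
15 | 2,2,4,4-tetraisopropylbenzo[f][1,3,5,2,4]trioxadisilepine-7-carbaldehyde | O=Cc1ccc2O[Si](C(C)C)(C(C)C)O[Si](C(C)C)(C(C)C)Oc2c1 | intermediate
16 | 2,2,4,4-tetraisopropylbenzo[f][1,3,5,2,4]trioxadisilepine-7-carboxylic acid | OC(=O)c1ccc2O[Si](C(C)C)(C(C)C)O[Si](C(C)C)(C(C)C)Oc2c1 | intermediate
17 | 2,2,4,4-tetraisopropylbenzo[f][1,3,5,2,4]trioxadisilepine-7-carbonyl chloride | O=C(Cl)c1ccc2O[Si](C(C)C)(C(C)C)O[Si](C(C)C)(C(C)C)Oc2c1 | intermediate
18 | allyl triketone: 12 carrying the bridged aroyl group on the carbon between its two ketones, (2R) | CC(C)=CCC/C(C)=C/C[C@](C(=O)C(C(=O)c1ccc2O[Si](C(C)C)(C(C)C)O[Si](C(C)C)(C(C)C)Oc2c1)C(=O)C(C/C=C(\C)CCC=C(C)C)C(C)=C)(C(=O)OC)CC=C | intermediate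
19 | methyl acrylate | C=CC(=O)OC | starting material
20 | enoate triketone: 18 with the allyl group extended to (2E)-4-methoxy-4-oxobut-2-en-1-yl, (2R) | CC(C)=CCC/C(C)=C/C[C@](C(=O)C(C(=O)c1ccc2O[Si](C(C)C)(C(C)C)O[Si](C(C)C)(C(C)C)Oc2c1)C(=O)C(C/C=C(\C)CCC=C(C)C)C(C)=C)(C(=O)OC)C/C=C/C(=O)OC | intermediate
21 | monocyclic trione: (2R,6R)-4-(bridged aroyl)-2,6-bis[(2E)-3,7-dimethylocta-2,6-dien-1-yl]-2-[(2E)-4-methoxy-4-oxobut-2-en-1-yl]-6-(prop-1-en-2-yl)cyclohexane-1,3,5-trione, the epimer with isopropenyl cis to the butenoate arm, formed together with its 6-epimer | CC(C)=CCC/C(C)=C/C[C@]1(C/C=C/C(=O)OC)C(=O)C(C(=O)c2ccc3O[Si](C(C)C)(C(C)C)O[Si](C(C)C)(C(C)C)Oc3c2)C(=O)[C@@](C/C=C(\C)CCC=C(C)C)(C(C)=C)C1=O | intermediate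
22 | methyl 2-[(1S,5S,7S)-3-(bridged aroyl)-1,5-bis[(2E)-3,7-dimethylocta-2,6-dien-1-yl]-4-hydroxy-8,8-dimethyl-2,9-dioxobicyclo[3.3.1]non-3-en-7-yl]acetate | CC(C)=CCC/C(C)=C/C[C@]12C[C@@H](CC(=O)OC)C(C)(C)[C@](C/C=C(\C)CCC=C(C)C)(C(=O)C(C(=O)c3ccc4O[Si](C(C)C)(C(C)C)O[Si](C(C)C)(C(C)C)Oc4c3)=C1O)C2=O | intermediate
23 | 2-[(1S,5S,7S)-3-(bridged aroyl)-1,5-bis[(2E)-3,7-dimethylocta-2,6-dien-1-yl]-4-hydroxy-8,8-dimethyl-2,9-dioxobicyclo[3.3.1]non-3-en-7-yl]acetaldehyde | CC(C)=CCC/C(C)=C/C[C@]12C[C@@H](CC=O)C(C)(C)[C@](C/C=C(\C)CCC=C(C)C)(C(=O)C(C(=O)c3ccc4O[Si](C(C)C)(C(C)C)O[Si](C(C)C)(C(C)C)Oc4c3)=C1O)C2=O | intermediate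
24 | isopropyltriphenylphosphonium iodide | CC(C)[P+](c1ccccc1)(c1ccccc1)c1ccccc1.[I-] | starting material
25 | (1S,5S,7R)-3-(bridged aroyl)-1,5-bis[(2E)-3,7-dimethylocta-2,6-dien-1-yl]-4-hydroxy-8,8-dimethyl-7-(3-methylbut-2-en-1-yl)bicyclo[3.3.1]non-3-ene-2,9-dione | CC(C)=CCC/C(C)=C/C[C@]12C[C@@H](CC=C(C)C)C(C)(C)[C@](C/C=C(\C)CCC=C(C)C)(C(=O)C(C(=O)c3ccc4O[Si](C(C)C)(C(C)C)O[Si](C(C)C)(C(C)C)Oc4c3)=C1O)C2=O | intermediate
26 | (1S,5S,7R)-3-(3,4-dihydroxybenzoyl)-1,5-bis[(2E)-3,7-dimethylocta-2,6-dien-1-yl]-4-hydroxy-8,8-dimethyl-7-(3-methylbut-2-en-1-yl)bicyclo[3.3.1]non-3-ene-2,9-dione | CC(C)=CCC/C(C)=C/C[C@]12C[C@@H](CC=C(C)C)C(C)(C)[C@](C/C=C(\C)CCC=C(C)C)(C(=O)C(C(=O)c3ccc(O)c(O)c3)=C1O)C2=O | target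

Total step count: 14. Longest linear sequence: 10 steps (steps 1, 2, 3, 5, 9, 10, 11, 12, 13, 14).

Steps most likely to fail

Step 11. What may go wrong: the Dieckmann stage has no facial bias at C1, so part of the material is diverted into the epimer that cannot close ring B; the amide base may deprotonate or attack the enoate arm; hydrogen-atom transfer may occur at the trisubstituted alkenes instead of the isopropenyl group. Fallback (sets out from 8, returns at 22): C1 is kept as an enolisable carbon through both ring closures and its geranyl group is introduced last, at the bridgehead. Soft-enolisation acylation of 8 with 3-methylbut-2-enoyl chloride (MgBr2·OEt2, i-Pr2NEt) should give the enone diketone F1. Magnesium-mediated C-aroylation with 17 should give the enone triketone F2, and cross-metathesis with 19 the enone enoate F3. γ-Deprotonation with lithium 2,2,6,6-tetramethylpiperidide and α-acylation by the C9 ester (vinylogous Dieckmann closure) should give the monocyclic isopropylidene trione F4, in which C1 is trigonal. SmI2 in THF/t-BuOH should then couple the alkylidene β-carbon C8 reductively with the enoate β-carbon C7, only the two electron-poor alkenes being reduced, to give the bicyclic bridgehead-CH trione F5. Bridgehead deprotonation of F5 at C1 with excess lithium 2,2,6,6-tetramethylpiperidide (dianion) and alkylation with 2 should give 22, the bicycle dictating the C1 configuration.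

Step 12. What may go wrong: over-reduction of the ester to the primary alcohol, or hydride addition to the C9 or aryl ketone. Fallback (sets out from 22, returns at 23): the oxidation level is adjusted through a thioester. Me3SnOH in 1,2-dichloroethane at 80 °C should cleave the methyl ester to the bicyclic acid F6; EtSH, EDC and DMAP should give the S-ethyl thioester F7; Et3SiH with Pd/C should reduce it to 23 (Fukuyama reduction), ketones and trisubstituted alkenes being inert.

Step 3. What may go wrong: insufficient facial discrimination or N-allylation of the lithio-enamine. Fallback (sets out from 3, returns at 8; no new compound, F0): palladium-catalysed asymmetric allylic alkylation of 3 with allyl acetate, [Pd(C3H5)Cl]2, a C2-symmetric trans-1,2-diaminocyclohexane bis(2-diphenylphosphinobenzamide) ligand and Cs2CO3 in toluene, the ligand enantiomer being chosen for the (R)-centre.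

Further compounds
F1 | step 11 | methyl (2R,4E)-5,9-dimethyl-2-(5-methyl-3-oxohex-4-enoyl)-2-(prop-2-en-1-yl)deca-4,8-dienoate | CC(C)=CCC/C(C)=C/C[C@](C(=O)CC(=O)C=C(C)C)(C(=O)OC)CC=C
F2 | step 11 | enone triketone: F1 carrying the bridged aroyl group on the carbon between its two ketones | CC(C)=CCC/C(C)=C/C[C@](C(=O)C(C(=O)c1ccc2O[Si](C(C)C)(C(C)C)O[Si](C(C)C)(C(C)C)Oc2c1)C(=O)C=C(C)C)(C(=O)OC)CC=C
F3 | step 11 | enone enoate: F2 with the allyl group extended to (2E)-4-methoxy-4-oxobut-2-en-1-yl | CC(C)=CCC/C(C)=C/C[C@](C(=O)C(C(=O)c1ccc2O[Si](C(C)C)(C(C)C)O[Si](C(C)C)(C(C)C)Oc2c1)C(=O)C=C(C)C)(C(=O)OC)C/C=C/C(=O)OC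
F4 | step 11 | monocyclic isopropylidene trione: (2R)-4-(bridged aroyl)-2-[(2E)-3,7-dimethylocta-2,6-dien-1-yl]-2-[(2E)-4-methoxy-4-oxobut-2-en-1-yl]-6-(propan-2-ylidene)cyclohexane-1,3,5-trione | CC(C)=CCC/C(C)=C/C[C@]1(C/C=C/C(=O)OC)C(=O)C(C(=O)c2ccc3O[Si](C(C)C)(C(C)C)O[Si](C(C)C)(C(C)C)Oc3c2)C(=O)C(=C(C)C)C1=O
F5 | step 11 | bicyclic bridgehead-CH trione: 22 with hydrogen in place of the C1 geranyl group, (1S,5S,7S) | CC(C)=CCC/C(C)=C/C[C@]12C[C@@H](CC(=O)OC)C(C)(C)[C@H](C(=O)C(C(=O)c3ccc4O[Si](C(C)C)(C(C)C)O[Si](C(C)C)(C(C)C)Oc4c3)=C1O)C2=O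
F6 | step 12 | bicyclic acid: the carboxylic acid of 22, (1S,5S,7S) | CC(C)=CCC/C(C)=C/C[C@]12C[C@@H](CC(=O)O)C(C)(C)[C@](C/C=C(\C)CCC=C(C)C)(C(=O)C(C(=O)c3ccc4O[Si](C(C)C)(C(C)C)O[Si](C(C)C)(C(C)C)Oc4c3)=C1O)C2=O
F7 | step 12 | S-ethyl thioester of F6, (1S,5S,7S) | CC(C)=CCC/C(C)=C/C[C@]12C[C@@H](CC(=O)SCC)C(C)(C)[C@](C/C=C(\C)CCC=C(C)C)(C(=O)C(C(=O)c3ccc4O[Si](C(C)C)(C(C)C)O[Si](C(C)C)(C(C)C)Oc4c3)=C1O)C2=O
F0 | step 3 | none | none
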